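common to all: coupling partner 0.216 M (in portions, 3); free catalyst 0.48 mM

| flask | substrate | remark | time |
|---|---|---|---|
| gamma | 0.34 M | run made earlier; portions every 12 min |  |
| eta | 0.53 M | run made earlier; portions every 12 min |  |
| flask | 0.24 M | the portions of coupling partner follow each other after 12 min, the first at the start | 50 min |

- gamma (time / min: substrate / %, product / %): 2.50: 98.8, 1.5; 5.00: 97.4, 2.8; 8.00: 96.1, 3.9; 15.0: 92.5, 8.3; 30.0: 85.5, 15.3
- eta (time / min: substrate / %, product / %): 6.00: 98.3, 2.3; 12.0: 96.2, 3.5; 20.0: 93.3, 7.0; 25.0: 91.1, 8.7; 30.0: 90.6, 10.2

(scatter of a reading: 0.5 percentage points)

- what may be going on: catalyst intermediate D -> free catalyst + product; substrate + free catalyst -> catalyst intermediate A; coupling partner + catalyst intermediate B -> catalyst intermediate C; catalyst intermediate C -> catalyst intermediate D; catalyst intermediate A -> catalyst intermediate B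
- the reaction counts as stopped when no species that holds the substrate changes by six tenths of a point or more over the second half of the time

- the state of affairs at 50 min: stopped, and by what, or still going (no working catalyst is left / all of the substrate has reacted / forward and back rates have come level / the coupling partner has run out first / it is still moving)
- conversion of substrate at 50 min
- amount of product at 50 min, in percent of the substrate charged

The easy step is a division. Product made by 30.0 min gives the gamma run a mean rate of 1.73 mM min⁻¹ and the eta run 1.80 mM min⁻¹. Catalyst charged over rate is the cycle time of one turnover: 0.277 min in gamma, 0.266 min in eta. With the catalyst forms taken as steady, each step adds its own term to that time, and the capture of substrate by free catalyst adds a term inversely proportional to the substrate concentration S. At a fixed concentration of coupling partner the rate then follows r = V·S/(K+S), where V is the rate at saturation by substrate. Mean substrate, reckoned from the product readings, was about 0.314 M in gamma and 0.503 M in eta, with the same catalyst and partner charges. The two runs therefore give K = 0.0351 M, the apparent Michaelis constant, the substrate concentration at which the rate is half of V, and V = 1.93 mM min⁻¹. The cycle times differ by 0.0110 min, and eta's product reading of 10.2% carries a scatter of 0.5 percentage points; K is a rough reading.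

This reckoning starts the flask at 1.68 mM min⁻¹. Falling substrate is the one slowing entered here. At that pace 0.0841 M would be consumed, and the rate at the substrate so left is 0.936 of the starting rate. The mean rate of 1.63 mM min⁻¹ gives this reckoning 33.9% product at 50 min, still moving. That is 0.0815 M, less than the whole charge of 0.216 M of coupling partner, the limiting reagent against 0.24 M of substrate.

The forecast is higher than this reckoning: it is still moving, conversion 37.5%, product 37%, holding that “the rate is essentially zero order in substrate, with the catalyst saturated”.

The simulation gives: it is still moving, conversion 30.7%, product 30.6%.

    catalyst intermediate D → free catalyst + product (k = 9.80 min⁻¹)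
    substrate + free catalyst → catalyst intermediate A (k = 46.0 L mol⁻¹ min⁻¹)
    coupling partner + catalyst intermediate B → catalyst intermediate C (k = 530 L mol⁻¹ min⁻¹)
    catalyst intermediate C → catalyst intermediate D (k = 12.0 min⁻¹)
    catalyst intermediate A → catalyst intermediate B (k = 64.0 min⁻¹)

The flask's mean rate was 1.47 mM min⁻¹, below the reckoned 1.63 mM min⁻¹. The same K applied to the neighbour flask with 0.41 M of substrate gives a start of 1.78 mM min⁻¹, a slowing factor of 0.979 and 21.4% product. That neighbour flask gave 21.0%, which is 0.0861 M of product against 0.0734 M in the flask.

The numbers in the tables come from a simulation with made-up constants; the scatter is artificial.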